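## Structural features

The target is a flavone, a benzo-fused 4-pyranone (rings A and C) joined through the C2–C1' single bond to an aryl ring B. It is fully aromatic and has no stereocentre, so no stereochemical relationship has to be set. Ring A is fully substituted and carries oxygen on every free position in the order 5-OH, 6-OMe, 7-OH, 8-OMe. Ring B carries three contiguous oxygens (3'-OH, 4'-OH, 5'-OMe), while C2' and C6' bear hydrogen. The fragile elements are the oxidation-prone 3',4'-catechol, the electron-rich polyphenolic ring A, the three aryl methyl ethers (which must not be cleaved or exchanged by Lewis acids), and the pyranone ring, which opens under strong nucleophilic base. The real difficulty is regiochemical: hydroxyl and methoxyl groups alternate on ring A and are differentiated on ring B, so each oxygen has to enter the route already carrying its final label. The key step exploits the fact that the chain C2'–C3'(O)–C4'(O)–C5'(O)–C6' of ring B is the carbon framework of a 3,5-dioxygenated 4-pyranone, so that replacing the ring oxygen of that heterocycle by the exocyclic carbon of a chromon-2-ylmethyl ylide creates C1', ring B and the C2–C1' junction in one operation.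

## Logic of the disconnections

**23 back to 21 (through 22).** The O4'–Si bond and the three benzylic C–O bonds on O5, O7 and O3' are cut. These are the only differences between 23 and 21, so the whole skeleton and all three methyl ethers are already in place. The forward step must spare the methyl ethers and the C2=C3 bond. Fluoride followed by neutral hydrogenolysis does this, and keeps the catechol masked until the last operation.

**21 back to 11 and 16 (through 17, 18, 19, 20).** The bonds C1'–C2' and C1'–C6' are cut. C1' is the only ring B carbon without hydrogen or oxygen and it carries ring C. Taking it from the exocyclic methylene of 11 leaves a five-carbon, three-oxygen unit that is 16, whose ring oxygen is the atom to be expelled. The gain is a convergent union of two fragments of similar size, with the three ring B oxygens already differentiated. The demands are these: 16 must be fully converted to 17 before it meets 18, carbon attack must occur at an α-carbon of 17, and a second, non-nucleophilic base must be present for 19 to reach 20. Compared with a one-base protocol, the design is improved by forming 18 with exactly one equivalent of a silylamide and adding a hindered amine only after the C–C bond is made.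

**11 back to 9 (through 10).** The C–P bond is cut, and before it the C–Br bond. The alcohol 9 is the stable storage form of the reactive allylic-type halide. The forward step needs a neutral bromination that tolerates benzyl ethers, followed by SN2 quaternisation in the same flask.

**9 back to 8.** The O5–benzyl bond is cut. The chelated 5-OH would quench the ylide and must be masked, but it arises free because ring A is closed from a symmetric precursor. The forward step needs phenol-selective alkylation next to a primary alcohol.

**8 back to 5 and 6 (through 7).** The C2–C3 and O1–C2 bonds are cut, which is the classical chromone disconnection. The ester 6 delivers C2 and the exocyclic carbon at the alcohol oxidation level, so no later redox step is needed. Because 5 is symmetric, either phenol closes to the same chromone. The forward step needs a polyanion Claisen condensation, and an acid treatment that closes the ring and removes the acetal without touching the benzyl ether.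

**5 back to 4.** The aryl–acyl bond C4a–C4 is cut. 4 has a single free ring position, flanked by both hydroxyls, so regiochemistry is automatic. The demand is a Lewis acid mild enough for the benzyl ether.

**4 back to 3, 2 and 1.** The two C–O bonds to the future O5 and O1, then two C–Br bonds, then the O7–benzyl bond are cut. 1 already holds the 6-OMe / 7-O / 8-OMe triad, and the two missing oxygens go to the positions that both methoxy groups activate. The forward steps need a clean 4,6-dibromination and a double hydroxylation.

**16 back to 14 (through 15).** The C2–C3 and C5–C6 bonds and both ring C–O bonds are cut: two one-carbon units and one molecule of water are added to a ketone that already carries the benzyloxy/methoxy differentiation. A neutral amide-acetal condensation is preferred to a double formate Claisen, because the second C–C bond then does not depend on a dianion.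

**14 back to 13 and 12.** The carbonyl is taken back to the alcohol, and the C–OMe bond to opening of the epoxide at its terminal carbon. Both are simple functional-group operations on a cheap three-carbon unit.

## Other disconnections considered

**Alternative 1:** Ring A is cut at C7–C8 and C5–C6, so that rings B and C are already present in the pyranone ester A1, which is methyl 6-[3,4-bis(benzyloxy)-5-methoxyphenyl]-2-(methoxymethyl)-4-oxo-4H-pyran-3-carboxylate.
- **Forward key step:** a lithium amide would deprotonate the methoxymethyl group of A1. The carbanion would be acylated by the Weinreb amide A2, which is N,2-dimethoxy-N-methylacetamide. The terminal enolate of the new ketone would then close onto the ring ester (Dieckmann) and tautomerise to the flavone A3, which is 2-[3,4-bis(benzyloxy)-5-methoxyphenyl]-5,7-dihydroxy-6,8-dimethoxy-4H-chromen-4-one.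
- **In its favour:** every oxygen of the crowded ring A is placed by construction, with no electrophilic substitution or aryl hydroxylation on a pentaoxygenated benzene. The individual events are ordinary enolate chemistry. A3 has 5-OH and 7-OH free, so one hydrogenolysis of two benzyl ethers finishes the synthesis.
- **Against it here:** A1 is a tetrasubstituted pyranone needing its own multi-step preparation, and ring B must be bought with its oxygens already differentiated. After the first acylation the most acidic proton is the internal one at C8, so closure needs a dianion. The tetrahedral adduct of A2 is a stable chelate that would have to collapse in the flask before the Dieckmann step. A strong amide base also threatens conjugate addition to, or opening of, the pyranone ring of A1.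
- **Comparison:** on structure it attacks the hardest ring directly, which the chosen plan solves by classical arene chemistry; that is a conceptual advantage. On mechanism it is better precedented than the pyrylium exchange, although the one-flask double acylation is demanding. Its endgame from A3 is better (one deprotection, no silyl ether). On step economy it is unlikely to be shorter, since A1 and its ring B building block together should cost at least as many steps as 11 and 16.

**Alternative 2:** Ring C is cut at C8a–O1, C4a–C4 and O1–C2.
- **Forward key step:** fluoride would act on the symmetric precursor A4, which is 5-(benzyloxy)-4,6-dimethoxy-2-(trimethylsilyl)-1,3-phenylene bis(trifluoromethanesulfonate), and release the aryne A5, which is 5-(benzyloxy)-4,6-dimethoxy-2,3-didehydrophenyl trifluoromethanesulfonate. The carboxylate of the acid A6, which is 3-[3,4-bis(benzyloxy)-5-methoxyphenyl]prop-2-ynoic acid, would add to A5, the aryl anion would take the acyl group, and the phenoxide would close onto the ynone. The product would be the flavone triflate A7, which is 7-(benzyloxy)-2-[3,4-bis(benzyloxy)-5-methoxyphenyl]-6,8-dimethoxy-4-oxo-4H-chromen-5-yl trifluoromethanesulfonate.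
- **In its favour:** three bonds and one ring are formed in a single mild operation, which is more than the chosen key step forms. The reaction type (aryne insertion into a carboxylic acid, then acyl shift and oxa-Michael closure) is known. A4 is symmetric, so either triflate may leave.
- **Against it here:** A4 is a hexasubstituted benzene that needs silylation between two oxygens and double triflation, probably starting from a compound like 4. The triple bond of A5 is flanked by a triflyloxy group on one side and a methoxy group on the other, both inductively withdrawing. The direction of carboxylate addition therefore rests only on the difference between these two groups, and the wrong direction would place the triflate at C8. The C5 triflate of A7 needs a separate hydrolysis before hydrogenolysis. Ring B in A6 must again come from a gallate-type building block with differentiated oxygens.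
- **Comparison:** on bond count and precedent of the key step this alternative is the better. On regiochemical security the chosen plan is the better, because its only choice (which α-carbon is attacked) is immaterial. On step economy the two are about equal, since A4 and A6 need at least the effort of 11 and 16 and the endgame from A7 is one step longer.

**Alternative 3:** Ring C is cut at C2=C3.
- **Forward key step:** the precursor is the acyl-stabilised ylide A8, which is 3,5-bis(benzyloxy)-4,6-dimethoxy-2-[(triphenylphosphoranylidene)acetyl]phenyl 3,4-bis(benzyloxy)-5-methoxybenzoate. On heating, the ylide carbon of A8 would attack the aryl ester carbonyl in the same molecule and expel the phosphine oxide. The product would be the flavone A9, which is 5,7-bis(benzyloxy)-2-[3,4-bis(benzyloxy)-5-methoxyphenyl]-6,8-dimethoxy-4H-chromen-4-one.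
- **In its favour:** intramolecular ester olefination to chromones is a known reaction type, run under neutral thermal conditions with no regiochemical question. A9 needs only one hydrogenolysis. On reliability and on the endgame this alternative is the better.
- **Against it here:** only one bond is formed, so both rings must arrive complete in A8. To reach A8, the two ortho hydroxyls of an intermediate like 5 must be differentiated, the acetyl group must be brominated and converted to the ylide, and the aroyl unit for ring B must arrive with its three oxygens already distinguished. Olefination of the ester carbonyl of A8 needs prolonged heating and competes with acyl migration.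
- **Comparison:** on structure the chosen plan gains ring B with automatic 3',4',5' differentiation from a three-carbon starting material and is more convergent than the assembly of A8. On mechanism the alternative is safer. On step economy the two are roughly equal.

Key step: step 11

Remark on the chemistry: 6, 12 and 13 are used as racemates, because the stereocentre of 6 is lost with the acetal in step 5 and that of 12 and 13 is lost on oxidation in step 9; 6 is assumed to be a catalogue compound.

## Route

Step 1
Reactants: 1 2,6-dimethoxyphenol (syringol)
Product: 2 2-(benzyloxy)-1,3-dimethoxybenzene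
Conditions: BnBr, K2CO3, DMF, 60 °C
Reagents that add atoms: benzyl bromide BrCc1ccccc1
Why: Williamson etherification of an acidic, moderately hindered phenol; the benzyl group becomes the O7 protecting group and removes the para-directing free hydroxyl before bromination.

Step 2
Reactants: 2 2-(benzyloxy)-1,3-dimethoxybenzene
Product: 3 3-(benzyloxy)-1,5-dibromo-2,4-dimethoxybenzene
Conditions: NBS (2.1 equiv), MeCN, 0 °C to rt, dark
Reagents that add atoms: N-bromosuccinimide O=C1CCC(=O)N1Br
Why: Electrophilic aromatic bromination; C4 and C6 are each ortho to one methoxy group and para to the other, whereas C5 is activated only by the twisted central benzyloxy group, so the two bromines should enter at C4 and C6 in turn.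

Step 3
Reactants: 3 3-(benzyloxy)-1,5-dibromo-2,4-dimethoxybenzene
Product: 4 5-(benzyloxy)-4,6-dimethoxybenzene-1,3-diol
Conditions: Pd2(dba)3 (cat.), tBuXPhos (cat.), KOH, 1,4-dioxane/H2O, 100 °C, Ar; then aq. HCl
Reagents that add atoms: potassium hydroxide [K+].[OH-]
Why: C–O coupling of aryl bromides with hydroxide, catalysed by Pd2(dba)3 and a bulky biaryl dialkylphosphine; each C–Br bond has only one ortho substituent and strict exclusion of air protects the electron-rich diol.

Step 4
Reactants: 4 5-(benzyloxy)-4,6-dimethoxybenzene-1,3-diol
Product: 5 1-[4-(benzyloxy)-2,6-dihydroxy-3,5-dimethoxyphenyl]ethan-1-one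
Conditions: Ac2O (1.2 equiv), BF3·OEt2 (3 equiv), EtOAc, 0 °C to rt; then aq. NaOAc, MeOH, 50 °C
Reagents that add atoms: acetic anhydride CC(=O)OC(C)=O
Why: Friedel–Crafts C-acylation (with Fries-type O-to-C transfer of any aryl acetate) at the only free ring position, which is ortho to both hydroxyls and para to the benzyloxy group; this phloroglucinol-type ring should react at or below room temperature, where aryl benzyl ethers tolerate BF3, and the buffered methanolysis breaks the difluoroboron chelate of the product.

Step 5
Reactants: 5 1-[4-(benzyloxy)-2,6-dihydroxy-3,5-dimethoxyphenyl]ethan-1-one; 6 ethyl 2-(oxan-2-yloxy)acetate (racemic)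
Product: 8 7-(benzyloxy)-5-hydroxy-2-(hydroxymethyl)-6,8-dimethoxy-4H-chromen-4-one, via diketone 7 (not isolated)
Conditions: 6 (1.5 equiv), LiN(SiMe3)2 (5 equiv), THF, −78 °C to rt; then conc. HCl, MeOH, 60 °C
Reagents that add atoms: none
Why: Crossed Claisen condensation of the acetophenone polyanion with the ester gives 7; acid then closes the chromone by attack of a chelated phenol on the more electrophilic aliphatic ketone, dehydrates, and cleaves the acetal. The symmetry of 5 removes any regiochemical question, and the di-ortho-substituted aryl ketone is a poor acceptor for the competing closure by the primary hydroxyl.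

Step 6
Reactants: 8 7-(benzyloxy)-5-hydroxy-2-(hydroxymethyl)-6,8-dimethoxy-4H-chromen-4-one
Product: 9 5,7-bis(benzyloxy)-2-(hydroxymethyl)-6,8-dimethoxy-4H-chromen-4-one
Conditions: BnBr, K2CO3, DMF, 60 °C
Reagents that add atoms: benzyl bromide BrCc1ccccc1
Why: Williamson benzylation of the chelated 5-hydroxyl, which needs warm DMF; K2CO3 does not deprotonate the primary alcohol, so only the phenol is alkylated.

Step 7
Reactants: 9 5,7-bis(benzyloxy)-2-(hydroxymethyl)-6,8-dimethoxy-4H-chromen-4-one
Product: 11 {[5,7-bis(benzyloxy)-6,8-dimethoxy-4-oxo-4H-chromen-2-yl]methyl}triphenylphosphonium bromide, via bromide 10 (not isolated)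
Conditions: CBr4, PPh3, CH2Cl2, 0 °C; then PPh3, toluene, 80 °C
Reagents that add atoms: carbon tetrabromide BrC(Br)(Br)Br; triphenylphosphine c1ccc(cc1)P(c1ccccc1)c1ccccc1
Why: Appel bromination under neutral conditions, then SN2 quaternisation of the activated primary bromide by triphenylphosphine; the salt should crystallise from toluene away from the neutral by-products.

Step 8
Reactants: 12 benzyl glycidyl ether (racemic)
Product: 13 1-(benzyloxy)-3-methoxypropan-2-ol (racemic)
Conditions: NaOMe (0.2 equiv), MeOH, 65 °C
Reagents that add atoms: methanol CO
Why: Base-mediated epoxide opening by methoxide at the unhindered terminal carbon; the resulting stereocentre is removed in step 9.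

Step 9
Reactants: 13 1-(benzyloxy)-3-methoxypropan-2-ol (racemic)
Product: 14 1-(benzyloxy)-3-methoxypropan-2-one
Conditions: TEMPO (cat.), KBr (cat.), NaOCl, NaHCO3, CH2Cl2/H2O, 0 °C
Reagents that add atoms: none
Why: Anelli oxidation of a secondary alcohol to the ketone under buffered biphasic conditions that leave both ethers untouched.

Step 10
Reactants: 14 1-(benzyloxy)-3-methoxypropan-2-one
Product: 16 3-(benzyloxy)-5-methoxy-4H-pyran-4-one, via bis-enaminone 15 (not isolated)
Conditions: tBuOCH(NMe2)2 (3 equiv), toluene, 110 °C; then 2 M HCl, THF, 50 °C
Reagents that add atoms: tert-butoxybis(dimethylamino)methane CN(C)C(OC(C)(C)C)N(C)C; water O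
Why: Amide-acetal condensation on both α-methylene groups gives 15 through neutral intermediates; aqueous acid hydrolyses one enaminone to the enol, which closes onto the other with loss of dimethylamine, the usual route from bis-enaminones to 3,5-disubstituted 4-pyranones.

Step 11
Reactants: 11 {[5,7-bis(benzyloxy)-6,8-dimethoxy-4-oxo-4H-chromen-2-yl]methyl}triphenylphosphonium bromide; 16 3-(benzyloxy)-5-methoxy-4H-pyran-4-one
Product: 21 5,7-bis(benzyloxy)-2-[3-(benzyloxy)-4-(tert-butyldimethylsilyloxy)-5-methoxyphenyl]-6,8-dimethoxy-4H-chromen-4-one, via pyrylium triflate 17 (not isolated), via ylide 18 (not isolated), via 2H-pyran adduct 19 (not isolated), via dienal ylide 20 (not isolated)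
Conditions: 16 (1.3 equiv), TBSOTf (1.2 equiv), CH2Cl2, 0 °C to rt; separately 11, NaN(SiMe3)2 (1.0 equiv), THF, −78 to 0 °C; combine at −78 °C; then iPr2NEt (2 equiv), −78 to 50 °C
Reagents that add atoms: tert-butyldimethylsilyl trifluoromethanesulfonate CC(C)(C)[Si](C)(C)OS(=O)(=O)C(F)(F)F
Why: Proposed new method: the ylide carbon of 18 should add to an α-carbon (C2 or the equivalent C6) of the preformed cation 17 to give the 2H-pyran 19, which has only one substituent at its sp3 carbon and therefore opens by retro-6π electrocyclisation; iPr2NEt then removes the P–CH proton, now vinylogous to the aldehyde as well as to the chromone carbonyl, to give 20. Intramolecular Wittig olefination of the aldehyde in 20 (6-exo-trig addition of the ylide carbon to C=O, then loss of Ph3PO from the oxaphosphetane) makes the second bond to C1' and closes ring B directly as a benzene, the silyl dienol ether ending as the aryl silyl ether of 21. The closest known reaction types are the conversion of 2,4,6-triarylpyrylium salts into benzenes by alkylidenephosphoranes or nitromethane anion, and the α-addition of carbon nucleophiles to 4-silyloxypyrylium and 4-silyloxybenzopyrylium triflates; new here are the α-unsubstituted 3,5-dioxygenated cation and the chromone-stabilised ylide. No stereocentre is created, and the geometry left at C2'=C3' by the ring opening is not binding, because it can equilibrate through the delocalised ylide 20 or through reclosure to 19. Regioselectivity is not required, since attack at either α-carbon of 17 leads to the same arene. Chemoselectivity is required: carbon attack on the pyrylium ring must win over silyl transfer to the chromone oxygen of 18, over attack through chromone C3 and over any reaction at the chromone carbonyl; complete silylation of 16 before mixing, a slight deficit of silyl triflate relative to 16, the much higher electrophilicity of the cation and late addition of the second base are meant to secure this.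

Step 12
Reactants: 21 5,7-bis(benzyloxy)-2-[3-(benzyloxy)-4-(tert-butyldimethylsilyloxy)-5-methoxyphenyl]-6,8-dimethoxy-4H-chromen-4-one
Product: 23 5,7-dihydroxy-2-(3,4-dihydroxy-5-methoxyphenyl)-6,8-dimethoxy-4H-chromen-4-one (5,7,3',4'-tetrahydroxy-6,8,5'-trimethoxyflavone), via phenol 22 (not isolated)
Conditions: KHF2, MeOH/THF, rt; then H2 (1 atm), Pd/C (10%), rt
Reagents that add atoms: none
Why: Fluoride cleaves the phenolic silyl ether under near-neutral conditions, and hydrogenolysis over Pd/C in the same flask removes the three benzyl ethers; aryl methyl ethers and the flavone C2=C3 bond are inert to both, and the catechol is liberated only in the final, oxygen-free operation.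

## Compound list

1 | 2,6-dimethoxyphenol (syringol) | COc1cccc(OC)c1O | starting material
2 | 2-(benzyloxy)-1,3-dimethoxybenzene | COc1cccc(OC)c1OCc1ccccc1 | intermediate
3 | 3-(benzyloxy)-1,5-dibromo-2,4-dimethoxybenzene | COc1c(Br)cc(Br)c(OC)c1OCc1ccccc1 | intermediate
4 | 5-(benzyloxy)-4,6-dimethoxybenzene-1,3-diol | COc1c(O)cc(O)c(OC)c1OCc1ccccc1 | intermediate
5 | 1-[4-(benzyloxy)-2,6-dihydroxy-3,5-dimethoxyphenyl]ethan-1-one | CC(=O)c1c(O)c(OC)c(OCc2ccccc2)c(OC)c1O | intermediate
6 | ethyl 2-(oxan-2-yloxy)acetate (racemic) | CCOC(=O)COC1CCCCO1 | starting material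
7 | 1-[4-(benzyloxy)-2,6-dihydroxy-3,5-dimethoxyphenyl]-4-(oxan-2-yloxy)butane-1,3-dione (racemic) | COc1c(O)c(C(=O)CC(=O)COC2CCCCO2)c(O)c(OC)c1OCc1ccccc1 | intermediate
8 | 7-(benzyloxy)-5-hydroxy-2-(hydroxymethyl)-6,8-dimethoxy-4H-chromen-4-one | COc1c(OCc2ccccc2)c(OC)c2oc(CO)cc(=O)c2c1O | intermediate
9 | 5,7-bis(benzyloxy)-2-(hydroxymethyl)-6,8-dimethoxy-4H-chromen-4-one | COc1c(OCc2ccccc2)c(OC)c2oc(CO)cc(=O)c2c1OCc1ccccc1 | intermediate
10 | 5,7-bis(benzyloxy)-2-(bromomethyl)-6,8-dimethoxy-4H-chromen-4-one | COc1c(OCc2ccccc2)c(OC)c2oc(CBr)cc(=O)c2c1OCc1ccccc1 | intermediate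
11 | {[5,7-bis(benzyloxy)-6,8-dimethoxy-4-oxo-4H-chromen-2-yl]methyl}triphenylphosphonium bromide | COc1c(OCc2ccccc2)c(OC)c2oc(C[P+](c3ccccc3)(c3ccccc3)c3ccccc3)cc(=O)c2c1OCc1ccccc1.[Br-] | intermediate
12 | benzyl glycidyl ether (racemic) | C(OCc1ccccc1)C1CO1 | starting material
13 | 1-(benzyloxy)-3-methoxypropan-2-ol (racemic) | COCC(O)COCc1ccccc1 | intermediate
14 | 1-(benzyloxy)-3-methoxypropan-2-one | COCC(=O)COCc1ccccc1 | intermediate
15 | 2-(benzyloxy)-1,5-bis(dimethylamino)-4-methoxypenta-1,4-dien-3-one (double-bond geometry not controlled and not relevant) | CN(C)C=C(OC)C(=O)C(OCc1ccccc1)=CN(C)C | intermediate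
16 | 3-(benzyloxy)-5-methoxy-4H-pyran-4-one | COc1cocc(OCc2ccccc2)c1=O | intermediate
17 | 3-(benzyloxy)-4-(tert-butyldimethylsilyloxy)-5-methoxypyrylium trifluoromethanesulfonate | COc1c[o+]cc(OCc2ccccc2)c1O[Si](C)(C)C(C)(C)C.[O-]S(=O)(=O)C(F)(F)F | intermediate
18 | 5,7-bis(benzyloxy)-6,8-dimethoxy-2-[(triphenylphosphoranylidene)methyl]-4H-chromen-4-one | COc1c(OCc2ccccc2)c(OC)c2oc(C=P(c3ccccc3)(c3ccccc3)c3ccccc3)cc(=O)c2c1OCc1ccccc1 | intermediate
19 | {[5,7-bis(benzyloxy)-6,8-dimethoxy-4-oxo-4H-chromen-2-yl][3-(benzyloxy)-4-(tert-butyldimethylsilyloxy)-5-methoxy-2H-pyran-2-yl]methyl}triphenylphosphonium trifluoromethanesulfonate (mixture of diastereomers; the regioisomeric adduct at C6 converges) | COC1=COC(C(c2cc(=O)c3c(OCc4ccccc4)c(OC)c(OCc4ccccc4)c(OC)c3o2)[P+](c2ccccc2)(c2ccccc2)c2ccccc2)C(OCc2ccccc2)=C1O[Si](C)(C)C(C)(C)C.[O-]S(=O)(=O)C(F)(F)F | intermediate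
20 | 5,7-bis(benzyloxy)-2-[(2E,4Z)-3-(benzyloxy)-4-(tert-butyldimethylsilyloxy)-5-methoxy-6-oxo-1-(triphenylphosphoranylidene)hexa-2,4-dien-1-yl]-6,8-dimethoxy-4H-chromen-4-one (geometry shown is the one that closes) | O=C/C(OC)=C(O[Si](C)(C)C(C)(C)C)\C(OCc1ccccc1)=C/C(=P(c1ccccc1)(c1ccccc1)c1ccccc1)c1cc(=O)c2c(OCc3ccccc3)c(OC)c(OCc3ccccc3)c(OC)c2o1 | intermediate
21 | 5,7-bis(benzyloxy)-2-[3-(benzyloxy)-4-(tert-butyldimethylsilyloxy)-5-methoxyphenyl]-6,8-dimethoxy-4H-chromen-4-one | COc1cc(-c2cc(=O)c3c(OCc4ccccc4)c(OC)c(OCc4ccccc4)c(OC)c3o2)cc(OCc2ccccc2)c1O[Si](C)(C)C(C)(C)C | intermediate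
22 | 5,7-bis(benzyloxy)-2-[3-(benzyloxy)-4-hydroxy-5-methoxyphenyl]-6,8-dimethoxy-4H-chromen-4-one | COc1cc(-c2cc(=O)c3c(OCc4ccccc4)c(OC)c(OCc4ccccc4)c(OC)c3o2)cc(OCc2ccccc2)c1O | intermediate
23 | 5,7-dihydroxy-2-(3,4-dihydroxy-5-methoxyphenyl)-6,8-dimethoxy-4H-chromen-4-one (5,7,3',4'-tetrahydroxy-6,8,5'-trimethoxyflavone) | COc1cc(-c2cc(=O)c3c(O)c(OC)c(O)c(OC)c3o2)cc(O)c1O | target

## Step count and least certain steps

Total step count: 12. Longest linear sequence: 9 steps (steps 1 to 7, then 11 and 12); the branch to 16 has 3 steps (steps 8 to 10).

**Step 11 (key step, new method).**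
- **What may go wrong:** silyl transfer from 17 to the carbonyl oxygen of 18, which would return 16 and a silylated, unreactive ylide; attack of 18 through chromone C3 instead of the ylide carbon; or failure of the ring-opened intermediate to reach the geometry needed for Wittig closure, so that it decomposes by hydrolysis of the silyl dienol ether.
- **Fallback (known chemistry):** it sets out from 5 and returns to the route at 23. Commercial methyl 3,4-dihydroxy-5-methoxybenzoate is dibenzylated (BnBr, K2CO3, DMF) to methyl 3,4-bis(benzyloxy)-5-methoxybenzoate F1. The polyanion of 5 (LiN(SiMe3)2, THF) undergoes Claisen condensation with it to give 1-[4-(benzyloxy)-2,6-dihydroxy-3,5-dimethoxyphenyl]-3-[3,4-bis(benzyloxy)-5-methoxyphenyl]propane-1,3-dione F2. Acid cyclodehydration (HCl, MeOH/THF, 60 °C) gives 7-(benzyloxy)-2-[3,4-bis(benzyloxy)-5-methoxyphenyl]-5-hydroxy-6,8-dimethoxy-4H-chromen-4-one F3, and hydrogenolysis (H2, Pd/C) gives 23.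

**Step 3.**
- **What may go wrong:** the catalyst stalls after the first hydroxylation because the phenoxide-bearing ring undergoes oxidative addition slowly; the second C–Br bond is protodebrominated; or the electron-rich resorcinolate is oxidised by traces of air in hot base.
- **Fallback:** it sets out from 3 and returns at 4. Double Miyaura borylation (B2pin2, PdCl2(dppf), KOAc, 1,4-dioxane, 90 °C) gives 2,2'-[5-(benzyloxy)-4,6-dimethoxy-1,3-phenylene]bis(4,4,5,5-tetramethyl-1,3,2-dioxaborolane) F4, which is oxidised with H2O2/NaOH at 0 °C to 4.

**Step 4.**
- **What may go wrong:** Lewis-acid-induced loss or migration of the benzyl group, or arrest at the O-acetate stage without transfer of the acyl group to carbon.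
- **Fallback:** it sets out from 4 and returns at 5. Both phenols are protected (MOMCl, iPr2NEt, CH2Cl2) to give 3-(benzyloxy)-2,4-dimethoxy-1,5-bis(methoxymethoxy)benzene F5. Directed ortho-lithiation between the two acetal oxygens (n-BuLi, THF, 0 °C) and trapping with N-methoxy-N-methylacetamide give 1-[4-(benzyloxy)-3,5-dimethoxy-2,6-bis(methoxymethoxy)phenyl]ethan-1-one F6. Methanolic HCl then removes both acetals to give 5.

**Step 5.**
- **What may go wrong:** incomplete C-acylation of the poorly soluble polyanion, self-condensation of the ester under excess base, or closure of the liberated primary hydroxyl onto the aryl ketone in competition with chromone formation.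
- **Fallback:** it sets out from 5 and returns at 8. Claisen condensation with diethyl oxalate (NaOEt, EtOH) gives ethyl 4-[4-(benzyloxy)-2,6-dihydroxy-3,5-dimethoxyphenyl]-2,4-dioxobutanoate F7. Acid cyclodehydration (HCl, EtOH, 70 °C) gives ethyl 7-(benzyloxy)-5-hydroxy-6,8-dimethoxy-4-oxo-4H-chromene-2-carboxylate F8, whose activated ester is reduced selectively (NaBH4, MeOH/THF, 0 °C) to 8.

**Step 10.**
- **What may go wrong:** the sequence stops after the first aminomethylenation, because the mono-enaminone is a vinylogous amide with a less acidic remaining methylene group.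
- **Fallback:** it sets out from 14 and returns at 16. Double Claisen formylation with ethyl formate and NaOEt in Et2O is driven by precipitation of disodium 2-(benzyloxy)-4-methoxy-3-oxopenta-1,4-diene-1,5-bis(olate) F9, which cyclodehydrates to 16 on acidification (HCl, EtOH).

## Further compounds

F1 | step 11 | methyl 3,4-bis(benzyloxy)-5-methoxybenzoate | COC(=O)c1cc(OC)c(OCc2ccccc2)c(OCc2ccccc2)c1
F2 | step 11 | 1-[4-(benzyloxy)-2,6-dihydroxy-3,5-dimethoxyphenyl]-3-[3,4-bis(benzyloxy)-5-methoxyphenyl]propane-1,3-dione | COc1cc(C(=O)CC(=O)c2c(O)c(OC)c(OCc3ccccc3)c(OC)c2O)cc(OCc2ccccc2)c1OCc1ccccc1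
F3 | step 11 | 7-(benzyloxy)-2-[3,4-bis(benzyloxy)-5-methoxyphenyl]-5-hydroxy-6,8-dimethoxy-4H-chromen-4-one | COc1cc(-c2cc(=O)c3c(O)c(OC)c(OCc4ccccc4)c(OC)c3o2)cc(OCc2ccccc2)c1OCc1ccccc1
F4 | step 3 | 2,2'-[5-(benzyloxy)-4,6-dimethoxy-1,3-phenylene]bis(4,4,5,5-tetramethyl-1,3,2-dioxaborolane) | COc1c(B2OC(C)(C)C(C)(C)O2)cc(B2OC(C)(C)C(C)(C)O2)c(OC)c1OCc1ccccc1
F5 | step 4 | 3-(benzyloxy)-2,4-dimethoxy-1,5-bis(methoxymethoxy)benzene | COCOc1cc(OCOC)c(OC)c(OCc2ccccc2)c1OC
F6 | step 4 | 1-[4-(benzyloxy)-3,5-dimethoxy-2,6-bis(methoxymethoxy)phenyl]ethan-1-one | CC(=O)c1c(OCOC)c(OC)c(OCc2ccccc2)c(OC)c1OCOC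
F7 | step 5 | ethyl 4-[4-(benzyloxy)-2,6-dihydroxy-3,5-dimethoxyphenyl]-2,4-dioxobutanoate | CCOC(=O)C(=O)CC(=O)c1c(O)c(OC)c(OCc2ccccc2)c(OC)c1O
F8 | step 5 | ethyl 7-(benzyloxy)-5-hydroxy-6,8-dimethoxy-4-oxo-4H-chromene-2-carboxylate | CCOC(=O)c1cc(=O)c2c(O)c(OC)c(OCc3ccccc3)c(OC)c2o1
F9 | step 10 | disodium 2-(benzyloxy)-4-methoxy-3-oxopenta-1,4-diene-1,5-bis(olate) | [Na+].[Na+].[O-]C=C(OC)C(=O)C(OCc1ccccc1)=C[O-]
A1 | alternative 1 | methyl 6-[3,4-bis(benzyloxy)-5-methoxyphenyl]-2-(methoxymethyl)-4-oxo-4H-pyran-3-carboxylate | COCc1oc(-c2cc(OC)c(OCc3ccccc3)c(OCc3ccccc3)c2)cc(=O)c1C(=O)OC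
A2 | alternative 1 | N,2-dimethoxy-N-methylacetamide | COCC(=O)N(C)OC
A3 | alternative 1 | 2-[3,4-bis(benzyloxy)-5-methoxyphenyl]-5,7-dihydroxy-6,8-dimethoxy-4H-chromen-4-one | COc1cc(-c2cc(=O)c3c(O)c(OC)c(O)c(OC)c3o2)cc(OCc2ccccc2)c1OCc1ccccc1
A4 | alternative 2 | 5-(benzyloxy)-4,6-dimethoxy-2-(trimethylsilyl)-1,3-phenylene bis(trifluoromethanesulfonate) | COc1c(OCc2ccccc2)c(OC)c(OS(=O)(=O)C(F)(F)F)c([Si](C)(C)C)c1OS(=O)(=O)C(F)(F)F
A5 | alternative 2 | 5-(benzyloxy)-4,6-dimethoxy-2,3-didehydrophenyl trifluoromethanesulfonate | COC1=C(OCc2ccccc2)C(OC)=C(OS(=O)(=O)C(F)(F)F)C#C1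
A6 | alternative 2 | 3-[3,4-bis(benzyloxy)-5-methoxyphenyl]prop-2-ynoic acid | COc1cc(C#CC(=O)O)cc(OCc2ccccc2)c1OCc1ccccc1
A7 | alternative 2 | 7-(benzyloxy)-2-[3,4-bis(benzyloxy)-5-methoxyphenyl]-6,8-dimethoxy-4-oxo-4H-chromen-5-yl trifluoromethanesulfonate | COc1cc(-c2cc(=O)c3c(OS(=O)(=O)C(F)(F)F)c(OC)c(OCc4ccccc4)c(OC)c3o2)cc(OCc2ccccc2)c1OCc1ccccc1
A8 | alternative 3 | 3,5-bis(benzyloxy)-4,6-dimethoxy-2-[(triphenylphosphoranylidene)acetyl]phenyl 3,4-bis(benzyloxy)-5-methoxybenzoate | COc1cc(C(=O)Oc2c(OC)c(OCc3ccccc3)c(OC)c(OCc3ccccc3)c2C(=O)C=P(c2ccccc2)(c2ccccc2)c2ccccc2)cc(OCc2ccccc2)c1OCc1ccccc1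
A9 | alternative 3 | 5,7-bis(benzyloxy)-2-[3,4-bis(benzyloxy)-5-methoxyphenyl]-6,8-dimethoxy-4H-chromen-4-one | COc1cc(-c2cc(=O)c3c(OCc4ccccc4)c(OC)c(OCc4ccccc4)c(OC)c3o2)cc(OCc2ccccc2)c1OCc1ccccc1
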